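**Retrosynthetic overview**
1. Target 7 (one ring, 31-membered, no stereocentre) is disconnected at the ester C–O bond in the oxidative sense, giving symmetric triacontane-1,30-diol 4. The ring is closed last, by dehydrogenative macrolactonisation.
2. Diol 4 is cut at the central C15–C16 bond into two identical C15 halves, joined by Kolbe decarboxylative dimerisation of 16-hydroxyhexadecanoic acid 3.
3. Acid 3 comes from saponification of the bulk musk lactone 16-hexadecanolide 1.
4. Ring order: the 17-membered ring of 1 is opened in step 1; the only ring of the target is formed in step 3.

Assumption: the SMILES is read as the lactone of 30-hydroxytriacontanoic acid (C30H58O2, 29 CH2 groups between the carbonyl carbon and the ring oxygen). It has no stereocentre, so there is no enantiomer to control.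

**Step 1**
Reactants: 1 16-hexadecanolide
Product: 3 16-hydroxyhexadecanoic acid, via potassium 16-hydroxyhexadecanoate 2 (not isolated)
Conditions: KOH (1.5 equiv), MeOH/H2O 9:1, reflux, 3 h; then 2 M HCl, 0 °C, pH 2; filter, dry below 40 °C
Reagents that add atoms: potassium hydroxide, [K+].[OH-]
Why: Saponification of an unstrained, unhindered macrolactone is irreversible, and cold acidification precipitates the hydroxy acid; no stereocentre is involved.

**Step 2**
Reactants: 3 16-hydroxyhexadecanoic acid (two molecules; about 10 % present as its potassium salt 2 during the electrolysis)
Product: 4 triacontane-1,30-diol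
Conditions: KOH (0.1 equiv), MeOH, 50–55 °C, smooth Pt anode and Pt cathode, undivided cell, 0.25 A/cm2, about 1.5 F/mol, polarity reversed every 2 min; cool, filter, recrystallise from toluene
Reagents that add atoms: none
Why: Kolbe electrolysis: anodic decarboxylation of the carboxylate at high current density gives primary 15-hydroxypentadecyl radicals that dimerise at the electrode to the C30 chain, and the remote primary hydroxyl is tolerated just as the methanol solvent is; no stereocentre is involved.

**Step 3**
Reactants: 4 triacontane-1,30-diol
Product: 7 oxacyclohentriacontan-2-one (30-triacontanolide), via 30-hydroxytriacontanal 5 (not isolated), via oxacyclohentriacontan-2-ol 6 (not isolated)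
Conditions: RuHCl(CO)(PNN) (5 mol %; PNN = 2-(tBu2PCH2)-6-(Et2NCH2)C5H3N), KOtBu (5 mol %), toluene, reflux, Ar sweep; 4 added over 20 h as a hot 20 mM toluene solution, final 2 mM; then 12 h; silica filtration
Reagents that add atoms: none
Why: Proposed new method: acceptorless dehydrogenative macrolactonisation of a symmetric α,ω-diol, in which the dearomatised divalent ruthenium pincer hydride formed from the precatalyst and KOtBu dehydrogenates one CH2OH to aldehyde 5, the distal hydroxyl adds to give the 31-membered lactol 6, and a second dehydrogenation made irreversible by sweeping out H2 gives the ester and so closes the ring through its C–O bond; because hemiacetal formation is a fast pre-equilibrium, ring versus chain is set by the effective molarity of strain-free large-ring closure (about 10^-2 M) against a sub-millimolar steady-state hydroxyl concentration, the lactone has no hydroxyl left and cannot over-oxidise, and any dialdehyde re-enters by hydrogen transfer from remaining alcohol; the closest known reactions are Ru-pincer dehydrogenative lactonisation of 1,4- to 1,6-diols and dehydrogenative polyesterification of long α,ω-diols at high concentration, neither shown for a macrolactone; the product has no stereocentre (racemic lactol 6 is oxidised away).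

**Compound list**
1 | 16-hexadecanolide (oxacycloheptadecan-2-one) | O=C1CCCCCCCCCCCCCCCO1 | starting material
2 | potassium 16-hydroxyhexadecanoate | [K+].[O-]C(=O)CCCCCCCCCCCCCCCO | intermediate
3 | 16-hydroxyhexadecanoic acid | OC(=O)CCCCCCCCCCCCCCCO | intermediate
4 | triacontane-1,30-diol | OCCCCCCCCCCCCCCCCCCCCCCCCCCCCCCO | intermediate
5 | 30-hydroxytriacontanal | O=CCCCCCCCCCCCCCCCCCCCCCCCCCCCCCO | intermediate
6 | oxacyclohentriacontan-2-ol (racemic lactol) | OC1CCCCCCCCCCCCCCCCCCCCCCCCCCCCCO1 | intermediate
7 | oxacyclohentriacontan-2-one (30-triacontanolide) | O=C1CCCCCCCCCCCCCCCCCCCCCCCCCCCCCO1 | target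

**Total step count:** 3
**Longest linear sequence:** 3 steps (1 → 3 → 4 → 7)

**Steps most likely to fail**

1. Step 3 (the proposed new step). The risks are intermolecular esterification giving linear and cyclic oligoesters, stalling at aldehyde 5, and catalyst loss by aldehyde decarbonylation. The fallback uses known chemistry, sets out from 4 and comes back to the route at 7. Diol 4 is desymmetrised with 48 % aqueous HBr (1.2 equiv) in refluxing toluene, the established selective monobromination of α,ω-diols, to give 30-bromotriacontan-1-ol F1. The remaining alcohol is oxidised with TEMPO (0.2 equiv) and PhI(OAc)2 (2.5 equiv) in CH2Cl2/MeCN/H2O at 35 °C to 30-bromotriacontanoic acid F2. F2 is then added by syringe pump (final 2 mM) to Cs2CO3 (1.5 equiv) in DMF at 80 °C. The cesium 30-bromotriacontanoate F3 formed in the flask closes by intramolecular SN2 O-alkylation (cesium carboxylate macrolactonisation of an ω-bromo acid) to 7. The ring is still closed through a C–O bond, now the alkyl C–O bond.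

2. Step 2. The risks are filming of the Pt anode by the poorly soluble C30 diol and two-electron (Hofer–Moest) side products such as C15 ethers, alkenes and esters. The fallback sets out from 3 and comes back at 4. Acid 3 is condensed with N-hydroxyphthalimide (1.05 equiv) and N,N'-diisopropylcarbodiimide (1.1 equiv, no DMAP, THF/CH2Cl2, 0 °C to rt) to the redox-active ester 1,3-dioxoisoindolin-2-yl 16-hydroxyhexadecanoate F4. F4 is homocoupled by the known nickel-electrocatalytic reductive doubly decarboxylative coupling of redox-active esters: NiCl2·6H2O with 2,2':6',2''-terpyridine (20 mol %), AgNO3 (0.3 equiv), carbon cathode, sacrificial Mg anode, NMP, rt, constant current. This is a cathodic, nickel-mediated radical coupling, so it has no carbocation channel and no anodic product film, and it gives 4 directly.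

3. Step 1. The chemistry is safe; the risk is practical. Salt 2 is a soap that can gel or emulsify on work-up, and the free hydroxy acid self-esterifies to estolides if dried hot. The fallback sets out from 1 and comes back at 3. Lactone 1 is opened by transesterification in benzyl alcohol (10 equiv) with NaOBn (0.1 equiv) at 60 °C to benzyl 16-hydroxyhexadecanoate F5, which can be chromatographed or crystallised. Hydrogenolysis (H2 1 atm, Pd/C 10 wt %, EtOAc/EtOH, rt), filtration and evaporation then deliver 3 under neutral conditions without aqueous work-up.

**Further compounds**
F1 | step 3 | 30-bromotriacontan-1-ol | OCCCCCCCCCCCCCCCCCCCCCCCCCCCCCCBr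
F2 | step 3 | 30-bromotriacontanoic acid | OC(=O)CCCCCCCCCCCCCCCCCCCCCCCCCCCCCBr
F3 | step 3 | cesium 30-bromotriacontanoate | [Cs+].[O-]C(=O)CCCCCCCCCCCCCCCCCCCCCCCCCCCCCBr
F4 | step 2 | 1,3-dioxoisoindolin-2-yl 16-hydroxyhexadecanoate | OCCCCCCCCCCCCCCCC(=O)ON1C(=O)c2ccccc2C1=O
F5 | step 1 | benzyl 16-hydroxyhexadecanoate | OCCCCCCCCCCCCCCCC(=O)OCc1ccccc1
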